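The dihydrofuran ring is disconnected at C3–C2 and O1–C2: furan C2 is delivered as a one-carbon sulfonium ylide, the remainder as an ortho-quinone methide. This is possible because ring A is a phloroglucinol whose benzylic C3 methylene and adjacent O1 phenoxide form a methide with an unsubstituted CH2 terminus. One annulation of base-labile 3,5-dibenzyloxy-2-(tosylmethyl)phenol with the ylide of a C2-symmetric trans-2,5-dimethylthiolanium acetate should build the ring, both bonds and the C2 stereocentre. The ester carbon then becomes the diarylmethine by reduction, aryl Grignard addition, Friedel–Crafts coupling at C8 of benzylated (+)-catechin, and hydrogenolysis.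

Key step: step 6

The enantiomer of the thiolanium ylide is to be chosen so that it gives the (S) configuration at furan C2. The sense of induction has to be determined on the first run; either hand of the salt is available by the same sequence.

Step 1
Reactants: 1 2,4,6-trihydroxybenzaldehyde
Product: 2 2,4-bis(benzyloxy)-6-hydroxybenzaldehyde
Conditions: BnBr (2.05 equiv), K2CO3, DMF, 0 °C → rt
Reagents that add atoms: benzyl bromide, BrCc1ccccc1
Why: Williamson etherification, in which the para hydroxyl and one ortho hydroxyl react while the remaining ortho hydroxyl, held in a hydrogen bond to the formyl oxygen, is the least nucleophilic and should stay free.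

Step 2
Reactants: 2 2,4-bis(benzyloxy)-6-hydroxybenzaldehyde
Product: 4 3,5-bis(benzyloxy)-2-[(4-methylbenzenesulfonyl)methyl]phenol, via benzylic alcohol 3 (not isolated)
Conditions: NaBH4, THF/MeOH, 0 °C; then p-TolSO2Na (4 equiv), aq. HCl to pH 3, 0 °C → rt
Reagents that add atoms: sodium p-toluenesulfinate, [Na+].[O-]S(=O)c1ccc(C)cc1
Why: Borohydride reduction of the aldehyde, then acid-promoted ionisation of the very electron-rich ortho-hydroxybenzyl alcohol and S-alkylation of the sulfinate (SN1-type sulfone formation); low temperature and immediate trapping by excess sulfinate should suppress over-reduction and self-condensation.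

Step 3
Reactants: 5 hexane-2,5-diol (one enantiomer)
Product: 6 hexane-2,5-diyl dimethanesulfonate
Conditions: MsCl, Et3N, CH2Cl2, 0 °C
Reagents that add atoms: methanesulfonyl chloride, CS(=O)(=O)Cl
Why: Sulfonylation of both secondary alcohols at oxygen, so that both carbon stereocentres are retained.

Step 4
Reactants: 6 hexane-2,5-diyl dimethanesulfonate
Product: 7 trans-2,5-dimethylthiolane
Conditions: Na2S·9H2O, EtOH, rt
Reagents that add atoms: sodium sulfide, [Na+].[Na+].[S-2]
Why: Double SN2 displacement by sulfide, the second one a 5-exo-tet ring closure, each with inversion, so that the enantiopure dimesylate should give the C2-symmetric trans thiolane.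

Step 5
Reactants: 7 trans-2,5-dimethylthiolane; 8 tert-butyl bromoacetate
Product: 9 trans-1-(2-tert-butoxy-2-oxoethyl)-2,5-dimethylthiolan-1-ium bromide
Conditions: acetone, rt, 48 h
Reagents that add atoms: none
Why: SN2 S-alkylation of the thioether by the activated alpha-bromo ester; the two ring arms on sulfur are related by the C2 axis, so sulfur is not stereogenic and a single salt should form.

Step 6
Reactants: 4 3,5-bis(benzyloxy)-2-[(4-methylbenzenesulfonyl)methyl]phenol; 9 trans-1-(2-tert-butoxy-2-oxoethyl)-2,5-dimethylthiolan-1-ium bromide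
Product: 13 tert-butyl (2S)-4,6-bis(benzyloxy)-2,3-dihydro-1-benzofuran-2-carboxylate, via quinone methide 10 (not isolated), via sulfonium ylide 11 (not isolated), via betaine 12 (not isolated)
Conditions: 9 (1.3 equiv, enantiomer chosen for the 2S ester), Cs2CO3 (3 equiv), CH2Cl2, −20 °C → rt
Reagents that add atoms: none
Why: Cs2CO3 deprotonates the phenol, which expels p-toluenesulfinate to give methide 10, and also deprotonates salt 9 to the ester-stabilised ylide 11; the ylide carbon adds to the exocyclic CH2 of 10 (conjugate addition driven by rearomatisation) to give betaine 12, whose phenoxide displaces the thiolane in a 5-exo-tet SN2 closure with inversion, so that the C3–C2 and O1–C2 bonds and the dihydrofuran ring form in one flask. The closest known reaction type is the [4+1] annulation of base-generated ortho-quinone methides from 2-(sulfonylmethyl)phenols with ester- or acyl-stabilised sulfonium ylides, including variants with chiral sulfonium groups. The single new stereocentre, furan C2, is controlled by the chosen C2-symmetric thiolanium group: it biases the face of the planar ylide that bonds to the methide, and, because the betaine carbon between ester and sulfonium can epimerise, it also selects the (2R) betaine that is taken to close faster to the (2S) ester. With an unsubstituted methide terminus no second stereocentre assists, so the level of induction is the open point, and the enantiomeric purity of 13 should be checked by chiral HPLC and raised by crystallisation. The step needs C-alkylation of the ylide at the methide carbon in preference to methide oligomerisation and to O-alkylation of the phenoxide by the salt; slow release of the methide by the heterogeneous base in the presence of excess ylide, and the two donor benzyloxy groups that temper the methide, should secure this.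

Step 7
Reactants: 13 tert-butyl (2S)-4,6-bis(benzyloxy)-2,3-dihydro-1-benzofuran-2-carboxylate
Product: 14 (2S)-4,6-bis(benzyloxy)-2,3-dihydro-1-benzofuran-2-carbaldehyde
Conditions: i-Bu2AlH (1.1 equiv), CH2Cl2, −78 °C; MeOH, then aq. potassium sodium tartrate
Reagents that add atoms: none
Why: Partial reduction of an alpha-alkoxy ester by i-Bu2AlH through the chelated aluminium hemiacetal, which releases the aldehyde only on work-up; C2 is not touched, and the aldehyde is used at once to avoid epimerisation.

Step 8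
Reactants: 14 (2S)-4,6-bis(benzyloxy)-2,3-dihydro-1-benzofuran-2-carbaldehyde; 15 4-bromo-1,2-bis(benzyloxy)benzene
Product: 17 [3,4-bis(benzyloxy)phenyl][(2S)-4,6-bis(benzyloxy)-2,3-dihydro-1-benzofuran-2-yl]methanol (both carbinol epimers), via aryl Grignard reagent 16 (not isolated)
Conditions: 15, Mg, THF, 40 °C; then 14, THF, −78 °C; aq. NH4Cl
Reagents that add atoms: none
Why: Grignard addition to the aldehyde at low temperature, faster than enolisation; the carbinol centre forms as a mixture of epimers, which does not matter because it is ionised in step 10.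

Step 9
Reactants: 18 (+)-catechin
Product: 19 (2R,3S)-5,7-bis(benzyloxy)-2-[3,4-bis(benzyloxy)phenyl]-3,4-dihydro-2H-chromen-3-ol
Conditions: BnBr (4.4 equiv), K2CO3, DMF, 0 °C → rt
Reagents that add atoms: benzyl bromide, BrCc1ccccc1
Why: Williamson etherification of the four phenols with a base too weak to alkylate the secondary 3-hydroxyl or to epimerise C2.

Step 10
Reactants: 17 [3,4-bis(benzyloxy)phenyl][(2S)-4,6-bis(benzyloxy)-2,3-dihydro-1-benzofuran-2-yl]methanol; 19 (2R,3S)-5,7-bis(benzyloxy)-2-[3,4-bis(benzyloxy)phenyl]-3,4-dihydro-2H-chromen-3-ol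
Product: 20 (2R,3S)-5,7-bis(benzyloxy)-2-[3,4-bis(benzyloxy)phenyl]-8-{(R)-[3,4-bis(benzyloxy)phenyl][(2S)-4,6-bis(benzyloxy)-2,3-dihydro-1-benzofuran-2-yl]methyl}-3,4-dihydro-2H-chromen-3-ol
Conditions: 19 (3 equiv), Bi(OTf)3 (5 mol %), CH2Cl2, 4 Å MS, −40 → 0 °C
Reagents that add atoms: none
Why: Acid-catalysed SN1 Friedel–Crafts alkylation in which both carbinol epimers ionise to one 3,4-dibenzyloxybenzylic cation that is captured by the phloroglucinol-type ring A of 19 at C8 (flanked by the ring oxygen and one benzyloxy group, less hindered than C6 and the usual site of electrophilic substitution); the (R) methine should arise from attack on the cation conformer whose furan C2–H eclipses the aryl plane (allylic 1,3-strain), on the face flanked by the small ring oxygen O1 and anti to the C3 methylene with its neighbouring 4-benzyloxy group, the epimer being removed by chromatography.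

Step 11
Reactants: 20 (2R,3S)-5,7-bis(benzyloxy)-2-[3,4-bis(benzyloxy)phenyl]-8-{(R)-[3,4-bis(benzyloxy)phenyl][(2S)-4,6-bis(benzyloxy)-2,3-dihydro-1-benzofuran-2-yl]methyl}-3,4-dihydro-2H-chromen-3-ol
Product: 21 (2R,3S)-2-(3,4-dihydroxyphenyl)-8-{(R)-(3,4-dihydroxyphenyl)[(2S)-4,6-dihydroxy-2,3-dihydro-1-benzofuran-2-yl]methyl}-3,4-dihydro-2H-chromene-3,5,7-triol
Conditions: H2 (1 atm), Pd(OH)2/C, THF/MeOH/H2O, rt
Reagents that add atoms: none
Why: Hydrogenolysis of the eight benzyl ethers under neutral conditions, which should leave the alkyl aryl ether bonds of both oxygen heterocycles, the diarylmethine and all four stereocentres untouched.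

Compound list
1 | 2,4,6-trihydroxybenzaldehyde | O=Cc1c(O)cc(O)cc1O | starting material
2 | 2,4-bis(benzyloxy)-6-hydroxybenzaldehyde | O=Cc1c(O)cc(OCc2ccccc2)cc1OCc1ccccc1 | intermediate
3 | 3,5-bis(benzyloxy)-2-(hydroxymethyl)phenol | OCc1c(O)cc(OCc2ccccc2)cc1OCc1ccccc1 | intermediate (not isolated)
4 | 3,5-bis(benzyloxy)-2-[(4-methylbenzenesulfonyl)methyl]phenol | Cc1ccc(cc1)S(=O)(=O)Cc1c(O)cc(OCc2ccccc2)cc1OCc1ccccc1 | intermediate
5 | hexane-2,5-diol (one C2-symmetric enantiomer; its hand not drawn in 5–7, 9, 11 or 12) | CC(O)CCC(C)O | starting material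
6 | hexane-2,5-diyl dimethanesulfonate (C2-symmetric) | CC(OS(C)(=O)=O)CCC(C)OS(C)(=O)=O | intermediate
7 | trans-2,5-dimethylthiolane | CC1CCC(C)S1 | intermediate
8 | tert-butyl bromoacetate | BrCC(=O)OC(C)(C)C | starting material
9 | trans-1-(2-tert-butoxy-2-oxoethyl)-2,5-dimethylthiolan-1-ium bromide | CC1CCC(C)[S+]1CC(=O)OC(C)(C)C.[Br-] | intermediate
10 | 3,5-bis(benzyloxy)-6-methylidenecyclohexa-2,4-dien-1-one | C=C1C(=O)C=C(OCc2ccccc2)C=C1OCc1ccccc1 | intermediate (not isolated)
11 | 2-tert-butoxy-1-(trans-2,5-dimethylthiolan-1-ium-1-yl)-2-oxoethan-1-ide (sulfonium ylide) | CC1CCC(C)[S+]1[CH-]C(=O)OC(C)(C)C | intermediate (not isolated)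
12 | 3,5-bis(benzyloxy)-2-[(2R)-3-tert-butoxy-2-(trans-2,5-dimethylthiolan-1-ium-1-yl)-3-oxopropyl]phenolate (betaine) | CC1CCC(C)[S+]1[C@H](Cc1c([O-])cc(OCc2ccccc2)cc1OCc1ccccc1)C(=O)OC(C)(C)C | intermediate (not isolated)
13 | tert-butyl (2S)-4,6-bis(benzyloxy)-2,3-dihydro-1-benzofuran-2-carboxylate | O(Cc3ccccc3)c1cc(OCc3ccccc3)c2c(c1)O[C@H](C(=O)OC(C)(C)C)C2 | intermediate
14 | (2S)-4,6-bis(benzyloxy)-2,3-dihydro-1-benzofuran-2-carbaldehyde | O(Cc3ccccc3)c1cc(OCc3ccccc3)c2c(c1)O[C@H](C=O)C2 | intermediate
15 | 4-bromo-1,2-bis(benzyloxy)benzene | Brc1ccc(OCc2ccccc2)c(OCc2ccccc2)c1 | starting material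
16 | [3,4-bis(benzyloxy)phenyl]magnesium bromide | Br[Mg]c1ccc(OCc2ccccc2)c(OCc2ccccc2)c1 | intermediate (not isolated)
17 | [3,4-bis(benzyloxy)phenyl][(2S)-4,6-bis(benzyloxy)-2,3-dihydro-1-benzofuran-2-yl]methanol, both carbinol epimers | O(Cc3ccccc3)c1cc(OCc3ccccc3)c2c(c1)O[C@H](C(O)c1ccc(OCc3ccccc3)c(OCc3ccccc3)c1)C2 | intermediate
18 | (+)-catechin, (2R,3S) | O[C@H]1Cc2c(O)cc(O)cc2O[C@@H]1c1ccc(O)c(O)c1 | starting material
19 | (2R,3S)-5,7-bis(benzyloxy)-2-[3,4-bis(benzyloxy)phenyl]-3,4-dihydro-2H-chromen-3-ol | O[C@H]1Cc2c(OCc3ccccc3)cc(OCc3ccccc3)cc2O[C@@H]1c1ccc(OCc3ccccc3)c(OCc3ccccc3)c1 | intermediate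
20 | (2R,3S)-5,7-bis(benzyloxy)-2-[3,4-bis(benzyloxy)phenyl]-8-{(R)-[3,4-bis(benzyloxy)phenyl][(2S)-4,6-bis(benzyloxy)-2,3-dihydro-1-benzofuran-2-yl]methyl}-3,4-dihydro-2H-chromen-3-ol | O(Cc4ccccc4)c1cc(OCc4ccccc4)c2c(c1)O[C@H]([C@H](c1ccc(OCc4ccccc4)c(OCc4ccccc4)c1)c1c(OCc4ccccc4)cc(OCc4ccccc4)c3c1O[C@H](c1ccc(OCc4ccccc4)c(OCc4ccccc4)c1)[C@@H](O)C3)C2 | intermediate
21 | (2R,3S)-2-(3,4-dihydroxyphenyl)-8-{(R)-(3,4-dihydroxyphenyl)[(2S)-4,6-dihydroxy-2,3-dihydro-1-benzofuran-2-yl]methyl}-3,4-dihydro-2H-chromene-3,5,7-triol | Oc1cc(O)c2c(c1)O[C@H]([C@H](c1ccc(O)c(O)c1)c1c(O)cc(O)c3c1O[C@H](c1ccc(O)c(O)c1)[C@@H](O)C3)C2 | target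

Total step count: 11
Longest linear sequence: 8 steps (steps 3, 4, 5, 6, 7, 8, 10 and 11, from the diol 5)

Steps most likely to fail

Step 6. The thiolanium group may transmit too little asymmetry to furan C2, and the methide may oligomerise before the ylide captures it. The fallback sets out from 4 and gives up asymmetric induction for a resolution. The achiral salt 1-(2-tert-butoxy-2-oxoethyl)thiolan-1-ium bromide F1, made from thiolane and 8, is used with Cs2CO3 in CH2Cl2 in the same annulation and should give racemic tert-butyl 4,6-bis(benzyloxy)-2,3-dihydro-1-benzofuran-2-carboxylate F2. The enantiomers are then separated by preparative chromatography on a chiral stationary phase with supercritical CO2. The unwanted tert-butyl (2R)-4,6-bis(benzyloxy)-2,3-dihydro-1-benzofuran-2-carboxylate F3 is set aside, and the (2S) ester comes back to the route as 13.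

Step 10. The cation may be attacked on its other face and give the (S) methine, it may be attacked at C6 of ring A of 19 and not at C8, and ring A of a second molecule of 17 may compete as the nucleophile. The fallback introduces the two aryl groups in the reverse order. This fixes the position on catechin through a halogen and makes the opposite face of attack the productive one. Setting out from 19, NBS in CH2Cl2 at −78 °C should give (2R,3S)-5,7-bis(benzyloxy)-2-[3,4-bis(benzyloxy)phenyl]-8-bromo-3,4-dihydro-2H-chromen-3-ol F4, and NaH with BnBr in DMF its 3-O-benzyl ether (2R,3S)-3,5,7-tris(benzyloxy)-2-[3,4-bis(benzyloxy)phenyl]-8-bromo-3,4-dihydro-2H-chromene F5. Bromine–lithium exchange with n-BuLi in THF at −78 °C gives the 8-lithio compound F6, which is added to aldehyde 14 to give the catechin-8-yl carbinol F7. F7 is ionised with catalytic Bi(OTf)3 in a large excess of commercial 1,2-bis(benzyloxy)benzene; the excess compensates for the low nucleophilicity of this arene. The catechol ring then adds to a cation stabilised by ring A of the catechin unit. In that cation, attack anti to O1 leads to the same (R) methine, in the nona-O-benzyl ether of 21 F8. Hydrogenolysis as in step 11 comes back to the route at 21.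

Step 2. Hydride may add to the methide that forms from the borate of 3 and give the ortho-methylphenol, and the benzylic cation may alkylate a second electron-rich ring before the sulfinate traps it. The fallback sets out from 2 and never exposes a benzylic alcohol. Reductive amination with Me2NH and NaBH(OAc)3 in 1,2-dichloroethane should give the stable Mannich base 3,5-bis(benzyloxy)-2-[(dimethylamino)methyl]phenol F9. Heating F9 with p-TolSO2Na in AcOH exchanges the amine for the sulfinate by elimination and re-addition through the same methide, and comes back to the route at 4.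

Further compounds
F1 | step 6 | 1-(2-tert-butoxy-2-oxoethyl)thiolan-1-ium bromide | CC(C)(C)OC(=O)C[S+]1CCCC1.[Br-]
F2 | step 6 | racemic tert-butyl 4,6-bis(benzyloxy)-2,3-dihydro-1-benzofuran-2-carboxylate | O(Cc3ccccc3)c1cc(OCc3ccccc3)c2c(c1)OC(C(=O)OC(C)(C)C)C2
F3 | step 6 | tert-butyl (2R)-4,6-bis(benzyloxy)-2,3-dihydro-1-benzofuran-2-carboxylate | O(Cc3ccccc3)c1cc(OCc3ccccc3)c2c(c1)O[C@@H](C(=O)OC(C)(C)C)C2
F4 | step 10 | (2R,3S)-5,7-bis(benzyloxy)-2-[3,4-bis(benzyloxy)phenyl]-8-bromo-3,4-dihydro-2H-chromen-3-ol | O[C@H]1Cc2c(OCc3ccccc3)cc(OCc3ccccc3)c(Br)c2O[C@@H]1c1ccc(OCc3ccccc3)c(OCc3ccccc3)c1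
F5 | step 10 | (2R,3S)-3,5,7-tris(benzyloxy)-2-[3,4-bis(benzyloxy)phenyl]-8-bromo-3,4-dihydro-2H-chromene | O(Cc3ccccc3)[C@H]1Cc2c(OCc3ccccc3)cc(OCc3ccccc3)c(Br)c2O[C@@H]1c1ccc(OCc3ccccc3)c(OCc3ccccc3)c1
F6 | step 10 | {(2R,3S)-3,5,7-tris(benzyloxy)-2-[3,4-bis(benzyloxy)phenyl]-3,4-dihydro-2H-chromen-8-yl}lithium | O(Cc3ccccc3)[C@H]1Cc2c(OCc3ccccc3)cc(OCc3ccccc3)c([Li])c2O[C@@H]1c1ccc(OCc3ccccc3)c(OCc3ccccc3)c1
F7 | step 10 | [(2S)-4,6-bis(benzyloxy)-2,3-dihydro-1-benzofuran-2-yl]{(2R,3S)-3,5,7-tris(benzyloxy)-2-[3,4-bis(benzyloxy)phenyl]-3,4-dihydro-2H-chromen-8-yl}methanol, both carbinol epimers | O(Cc4ccccc4)c1cc(OCc4ccccc4)c2c(c1)O[C@H](C(O)c1c(OCc4ccccc4)cc(OCc4ccccc4)c3c1O[C@H](c1ccc(OCc4ccccc4)c(OCc4ccccc4)c1)[C@@H](OCc4ccccc4)C3)C2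
F8 | step 10 | nona-O-benzyl ether of 21: (2R,3S)-3,5,7-tris(benzyloxy)-2-[3,4-bis(benzyloxy)phenyl]-8-{(R)-[3,4-bis(benzyloxy)phenyl][(2S)-4,6-bis(benzyloxy)-2,3-dihydro-1-benzofuran-2-yl]methyl}-3,4-dihydro-2H-chromene | O(Cc4ccccc4)c1cc(OCc4ccccc4)c2c(c1)O[C@H]([C@H](c1ccc(OCc4ccccc4)c(OCc4ccccc4)c1)c1c(OCc4ccccc4)cc(OCc4ccccc4)c3c1O[C@H](c1ccc(OCc4ccccc4)c(OCc4ccccc4)c1)[C@@H](OCc4ccccc4)C3)C2
F9 | step 2 | 3,5-bis(benzyloxy)-2-[(dimethylamino)methyl]phenol | CN(C)Cc1c(O)cc(OCc2ccccc2)cc1OCc1ccccc1
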